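**Plan**
1. Cuts, in retrosynthetic order: the seven O–CH3 bonds; the Cα–Cβ bond of the seven-membered ring, traced back to an eight-membered cyclic amine Cα–NH–Cβ whose nitrogen is deleted; N–Cβ and Cβ–ring B (amide, then Bischler–Napieralski); C10–C10a (Friedel–Crafts hydroarylation); C9=C10 (Horner–Wadsworth–Emmons); the A–C biaryl bond (Suzuki–Miyaura).
2. Forward ring order: biaryl A–C, then the six-membered ring of the 9,10-dihydrophenanthrene, then a temporary eight-membered aza ring through ring B, then the seven-membered carbocycle by ring contraction, then the heptaphenol.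
3. Feature used: Cα is benzylic (ring C) and Cβ is doubly benzylic (rings B and D, each with a para oxygen), and neither has a β-hydrogen. A Cα–N–Cβ amine is therefore a dibenzylic amine whose N2 extrusion leaves a stabilised radical pair that can only recombine. C6′ of ring B is para to an oxygen, so the aza ring can be closed by electrophilic substitution.
4. Helper atom: the nitrogen comes in as the nitrile on ring C, which also steers the Friedel–Crafts closure to the correct ortho carbon, and leaves as N2 in the key step.
5. Stereochemistry: C10 (R) by resolution of the racemic dihydrophenanthrene nitrile on a chiral stationary phase; Cβ (S) is set in the key step under control of C10.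

Key step: step 8

Locants: ring A is the dimethoxy ring of the dihydrophenanthrene (C4b–C8a) and ring C its other benzo ring (C1–C4a, C10a); C9 is the CH2 and C10 the CH. Ring B is the 3,4-dioxygenated aryl on C10 (C1′ on C10; C6′ is the free ortho carbon para to the 3′-oxygen). Cα is the CH2 on C1; Cβ is the CH that carries ring D, the pendant 3,4-dioxygenated aryl.
Remark: all phenols are carried as methyl ethers; compounds 1, 2, 4, 9 and the anomeric amide of step 8 are taken as commercial.

Step 1
Reactants: 1 2-bromo-3,5-dimethoxybenzaldehyde; 2 (3-cyano-5-methoxyphenyl)boronic acid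
Product: 3 2′-formyl-4′,5,6′-trimethoxy[1,1′-biphenyl]-3-carbonitrile
Conditions: Pd(OAc)2 (3 mol%), SPhos (6 mol%), K3PO4, toluene/H2O (10:1), 90 °C
Reagents that add atoms: none
Why: Suzuki–Miyaura coupling in which the SPhos-ligated palladium catalyst should handle the doubly ortho-substituted bromide while aldehyde and nitrile stay inert; no stereocentre is formed.

Step 2
Reactants: 3 2′-formyl-4′,5,6′-trimethoxy[1,1′-biphenyl]-3-carbonitrile; 4 diethyl (3,4-dimethoxybenzyl)phosphonate
Product: 5 2′-[(E)-2-(3,4-dimethoxyphenyl)ethenyl]-4′,5,6′-trimethoxy[1,1′-biphenyl]-3-carbonitrile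
Conditions: KOtBu, THF, 0 °C to rt
Reagents that add atoms: none
Why: Horner–Wadsworth–Emmons olefination of an aryl aldehyde with a benzylphosphonate anion should give the (E)-stilbene, and the stabilised anion should not attack the aryl nitrile at this temperature.

Step 3
Reactants: 5 2′-[(E)-2-(3,4-dimethoxyphenyl)ethenyl]-4′,5,6′-trimethoxy[1,1′-biphenyl]-3-carbonitrile
Product: 6 rac-10-(3,4-dimethoxyphenyl)-3,5,7-trimethoxy-9,10-dihydrophenanthrene-1-carbonitrile
Conditions: TfOH (20 mol%), (CF3)2CHOH/CH2Cl2 (1:1), 0.005 M, 0 °C to rt
Reagents that add atoms: none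
Why: Brønsted-acid hydroarylation (intramolecular Friedel–Crafts alkylation) of a 2-styrylbiaryl, in which protonation at C9 gives the C10 cation stabilised by the para-methoxy group of ring B and ring C closes the six-membered ring at the ortho carbon that is para to its methoxy group and ortho (not para) to the nitrile; C10 forms as the racemate, and alkylation of ring A is held back by dilution and is reversible.

Step 4
Reactants: 6 rac-10-(3,4-dimethoxyphenyl)-3,5,7-trimethoxy-9,10-dihydrophenanthrene-1-carbonitrile
Product: 7 (10R)-10-(3,4-dimethoxyphenyl)-3,5,7-trimethoxy-9,10-dihydrophenanthrene-1-carbonitrile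
Conditions: preparative SFC on amylose tris(3,5-dimethylphenylcarbamate), CO2/MeOH, 35 °C
Reagents that add atoms: none
Why: Resolution of a rigid neutral racemate on a polysaccharide chiral stationary phase is where the absolute configuration at C10 enters; the (R)-enantiomer is to be assigned by anomalous-dispersion X-ray or VCD before it is carried on.

Step 5
Reactants: 7 (10R)-10-(3,4-dimethoxyphenyl)-3,5,7-trimethoxy-9,10-dihydrophenanthrene-1-carbonitrile
Product: 8 [(10R)-10-(3,4-dimethoxyphenyl)-3,5,7-trimethoxy-9,10-dihydrophenanthren-1-yl]methanamine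
Conditions: LiAlH4, THF, 0 °C to reflux; then aqueous NaOH work-up
Reagents that add atoms: none
Why: Hydride reduction of an aryl nitrile to the benzylic primary amine, with nothing else in 7 reducible and the C10–H not deprotonated, so the stereocentre should be untouched.

Step 6
Reactants: 8 [(10R)-10-(3,4-dimethoxyphenyl)-3,5,7-trimethoxy-9,10-dihydrophenanthren-1-yl]methanamine; 9 3,4-dimethoxybenzoyl chloride
Product: 10 N-{[(10R)-10-(3,4-dimethoxyphenyl)-3,5,7-trimethoxy-9,10-dihydrophenanthren-1-yl]methyl}-3,4-dimethoxybenzamide
Conditions: Et3N, CH2Cl2, 0 °C to rt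
Reagents that add atoms: none
Why: N-acylation of a primary amine by an acid chloride brings in ring D and the future Cβ as the amide carbon.

Step 7
Reactants: 10 N-{[(10R)-10-(3,4-dimethoxyphenyl)-3,5,7-trimethoxy-9,10-dihydrophenanthren-1-yl]methyl}-3,4-dimethoxybenzamide
Product: 12 (10R)-eight-membered cyclic amine CαH2–NH–CβH(ring D) with Cβ bonded to C6′ of ring B (both Cβ epimers), via cyclic imine 11 (not isolated)
Conditions: Tf2O, 2-chloropyridine, CH2Cl2 (0.01 M), −78 to 40 °C; then NaBH4, MeOH, 0 °C
Reagents that add atoms: none
Why: Bischler–Napieralski cyclodehydration in which the N-benzyl nitrilium ion is attacked by C6′ of ring B (para to the 3′-methoxy group), the linear nitrilium being easily spanned by an eight-membered transition state as in other dibenzo-fused medium-ring imines, and NaBH4 then reduces the C=N; the Cβ–N stereocentre is left uncontrolled because step 8 erases it.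

Step 8
Reactants: 12 (10R)-eight-membered cyclic amine CαH2–NH–CβH(ring D) with Cβ bonded to C6′ of ring B (both Cβ epimers)
Product: 15 (10R,βS)-heptamethyl ether of the target, via N-amino amide 13 (not isolated), via isodiazene 14 (not isolated)
Conditions: N-(benzyloxy)-N-(pivaloyloxy)-4-(trifluoromethyl)benzamide (1.5 equiv), degassed THF (0.02 M), 45 °C
Reagents that add atoms: none
Why: The ring nitrogen of 12 displaces pivalate from the amide nitrogen of the anomeric amide to give 13, which expels benzyl 4-(trifluoromethyl)benzoate to give isodiazene 14, and loss of N2 leaves a singlet 1,7-diradical (benzylic at Cα, diarylmethyl at Cβ) that collapses to the Cα–Cβ bond. The closest known reaction type is the nitrogen deletion of dibenzylic secondary amines, cyclic ones included, with anomeric amides, the modern form of the oxidative N2 extrusion from N-aminodibenzylamines. The seven-membered ring (C10, C1′ and C6′ of ring B, Cβ, Cα, C1 and C10a of ring C) closes by intramolecular radical–radical recombination, formally a contraction of the eight-membered aza ring by one atom. Cβ is the only new stereocentre and is controlled by C10: the dihydrophenanthrene keeps C9 near the plane of ring C and so forces ring B onto one face, Cα can reach only one face of the planar Cβ radical, and on that radical ring D turns toward the unsubstituted C5′–H and away from C10 (allylic 1,3-strain), which should place H at Cβ cis to H at C10, that is (S). Both Cβ epimers of 12 pass through the same diradical, so the stereocentre made in step 7 does not matter. The step needs recombination to win over hydrogen abstraction, dimerisation and disproportionation; the tether keeps the two centres together, neither carries a β-hydrogen, and dilute degassed THF removes the bimolecular paths.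

Step 9
Reactants: 15 (10R,βS)-heptamethyl ether of the target
Product: 16 CNP0306974.1, the (10R,βS)-heptaphenol
Conditions: BBr3 (14 equiv), CH2Cl2, −78 °C to rt; then MeOH, H2O; under argon
Reagents that add atoms: none
Why: Lewis-acid cleavage of all seven aryl methyl ethers by BBr3, the standard last step for permethylated stilbene oligomers, should leave both benzylic stereocentres untouched at low temperature, and argon protects the catechols and the dihydrophenanthrene from oxidation.

**Compound list**
1 | 2-bromo-3,5-dimethoxybenzaldehyde | COc1cc(OC)c(Br)c(C=O)c1 | starting material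
2 | (3-cyano-5-methoxyphenyl)boronic acid | COc1cc(C#N)cc(c1)B(O)O | starting material
3 | 2′-formyl-4′,5,6′-trimethoxy[1,1′-biphenyl]-3-carbonitrile | COc1cc(OC)c(-c2cc(OC)cc(C#N)c2)c(C=O)c1 | intermediate
4 | diethyl (3,4-dimethoxybenzyl)phosphonate | CCOP(=O)(Cc1ccc(OC)c(OC)c1)OCC | starting material
5 | 2′-[(E)-2-(3,4-dimethoxyphenyl)ethenyl]-4′,5,6′-trimethoxy[1,1′-biphenyl]-3-carbonitrile | COc1cc(OC)c(-c2cc(OC)cc(C#N)c2)c(/C=C/c2ccc(OC)c(OC)c2)c1 | intermediate
6 | rac-10-(3,4-dimethoxyphenyl)-3,5,7-trimethoxy-9,10-dihydrophenanthrene-1-carbonitrile | COc1cc(OC)c2c(c1)CC(c1ccc(OC)c(OC)c1)c1c(C#N)cc(OC)cc1-2 | intermediate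
7 | (10R)-10-(3,4-dimethoxyphenyl)-3,5,7-trimethoxy-9,10-dihydrophenanthrene-1-carbonitrile | COc1cc(OC)c2c(c1)C[C@H](c1ccc(OC)c(OC)c1)c1c(C#N)cc(OC)cc1-2 | intermediate
8 | [(10R)-10-(3,4-dimethoxyphenyl)-3,5,7-trimethoxy-9,10-dihydrophenanthren-1-yl]methanamine | COc1cc(OC)c2c(c1)C[C@H](c1ccc(OC)c(OC)c1)c1c(CN)cc(OC)cc1-2 | intermediate
9 | 3,4-dimethoxybenzoyl chloride | COc1ccc(cc1OC)C(Cl)=O | starting material
10 | N-{[(10R)-10-(3,4-dimethoxyphenyl)-3,5,7-trimethoxy-9,10-dihydrophenanthren-1-yl]methyl}-3,4-dimethoxybenzamide | COc1cc(OC)c2c(c1)C[C@H](c1ccc(OC)c(OC)c1)c1c(CNC(=O)c3ccc(OC)c(OC)c3)cc(OC)cc1-2 | intermediate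
11 | (10R)-cyclic imine: CαH2–N=Cβ(3,4-dimethoxyphenyl) spanning C1 of the dihydrophenanthrene and C6′ of ring B (eight-membered ring) | COc1cc(OC)c2c(c1)C[C@@H]1c3cc(OC)c(OC)cc3C(c3ccc(OC)c(OC)c3)=NCc3cc(OC)cc-2c31 | intermediate (not isolated)
12 | (10R)-cyclic secondary amine: as 11 with CαH2–NH–CβH(3,4-dimethoxyphenyl); both Cβ epimers | COc1cc(OC)c2c(c1)C[C@@H]1c3cc(OC)c(OC)cc3C(c3ccc(OC)c(OC)c3)NCc3cc(OC)cc-2c31 | intermediate
13 | N-amino amide: 12 with N(OCH2Ph)C(=O)C6H4-4-CF3 on the ring nitrogen | COc1cc(OC)c2c(c1)C[C@@H]1c3cc(OC)c(OC)cc3C(c3ccc(OC)c(OC)c3)N(N(OCc3ccccc3)C(=O)c3ccc(cc3)C(F)(F)F)Cc3cc(OC)cc-2c31 | intermediate (not isolated)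
14 | isodiazene (1,1-diazene): 12 with N+=N− in place of N–H | COc1cc(OC)c2c(c1)C[C@@H]1c3cc(OC)c(OC)cc3C(c3ccc(OC)c(OC)c3)[N+](=[N-])Cc3cc(OC)cc-2c31 | intermediate (not isolated)
15 | (10R,βS)-heptamethyl ether of the target: 3,5,7-trimethoxy-9,10-dihydrophenanthrene whose C10 and Cα (CH2 on C1) are bridged by 4,5-dimethoxy-1,2-phenylene–CβH(3,4-dimethoxyphenyl); H at C10 and H at Cβ cis | COc1cc(OC)c2c(c1)C[C@@H]1c3cc(OC)c(OC)cc3[C@H](c3ccc(OC)c(OC)c3)Cc3cc(OC)cc-2c31 | intermediate
16 | CNP0306974.1, the (10R,βS)-heptaphenol corresponding to 15 | Oc1cc(O)c2c(c1)C[C@@H]1c3cc(O)c(O)cc3[C@H](c3ccc(O)c(O)c3)Cc3cc(O)cc-2c31 | target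

**Step count and risks**
Total step count: 9. Longest linear sequence: 9 steps (from 1 to 16).

Steps most likely to fail:

Step 8. The 1,7-diradical may abstract hydrogen or couple through a ring position instead of recombining at carbon. Recombination may also show poor facial selectivity at Cβ, or keep the configuration of the amine instead of converging. The fallback sets out from 7 and comes back at 15, and makes the Cα–Cβ bond by olefination before the ring is closed. Nitrile 7 is reduced with i-Bu2AlH (toluene, −78 °C, aqueous acid work-up) to (10R)-10-(3,4-dimethoxyphenyl)-3,5,7-trimethoxy-9,10-dihydrophenanthrene-1-carbaldehyde F1. F1 is olefinated with phosphonate 4 (KOtBu, THF) to the (E)-stilbene F2. F2 is treated with catalytic TfOH in (CF3)2CHOH/CH2Cl2 at high dilution. Protonation at Cα gives the Cβ cation stabilised by ring D, and C6′ of ring B captures it in a Friedel–Crafts closure of the seven-membered ring to 15. This closure is reversible, so the Cβ ratio is under thermodynamic rather than kinetic control; epimers would be separated before step 9.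

Step 7. Closure of the eight-membered ring may be slow, which would allow loss of the benzyl group from the nitrilium ion (von Braun-type fragmentation) or intermolecular attack by ring A. The fallback sets out from 8 and comes back at 12, and brings ring D in as a nucleophile. Amine 8 is formylated (HCO2Et, reflux) to the formamide F3. Tf2O/2-chloropyridine closes the small, unhindered H–C≡N+ nitrilium onto C6′ of ring B to give the cyclic aldimine F4. Addition of 3,4-(MeO)2C6H3Li (from 4-bromoveratrole and n-BuLi; THF, −78 °C) to the C=N gives 12.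

Step 3. Intermolecular Friedel–Crafts alkylation of the electron-rich ring A (oligomerisation) may outrun closure onto the nitrile-deactivated ring C, and some closure may occur at the ortho carbon next to the methoxy group. The fallback sets out from 5 and comes back at 6 with no new compound (F0). Stilbene 5 is irradiated (about 300 nm, degassed MeCN, no oxidant). This is the non-oxidative photocyclisation of a 2-styrylbiaryl: a 6π-electrocyclisation forms C10–C10a and a 1,5-hydrogen shift restores ring C. No cation is formed, so ring A cannot be alkylated.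

**Further compounds**
F1 | step 8 | (10R)-10-(3,4-dimethoxyphenyl)-3,5,7-trimethoxy-9,10-dihydrophenanthrene-1-carbaldehyde | COc1cc(OC)c2c(c1)C[C@H](c1ccc(OC)c(OC)c1)c1c(C=O)cc(OC)cc1-2
F2 | step 8 | (10R)-10-(3,4-dimethoxyphenyl)-1-[(E)-2-(3,4-dimethoxyphenyl)ethenyl]-3,5,7-trimethoxy-9,10-dihydrophenanthrene | COc1cc(OC)c2c(c1)C[C@H](c1ccc(OC)c(OC)c1)c1c(/C=C/c3ccc(OC)c(OC)c3)cc(OC)cc1-2
F3 | step 7 | N-{[(10R)-10-(3,4-dimethoxyphenyl)-3,5,7-trimethoxy-9,10-dihydrophenanthren-1-yl]methyl}formamide | COc1cc(OC)c2c(c1)C[C@H](c1ccc(OC)c(OC)c1)c1c(CNC=O)cc(OC)cc1-2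
F4 | step 7 | (10R)-cyclic aldimine: as 11 with H in place of ring D on Cβ | COc1cc(OC)c2c(c1)C[C@@H]1c3cc(OC)c(OC)cc3C=NCc3cc(OC)cc-2c31
F0 | step 3 | none | none
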